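## Retrosynthetic overview

1. Feature: the benzo ring of unit A (7-hydroxy-6,8-dimethoxycoumarin, O1 to C8a) bears oxygen on C6, C7, C8 and C8a. As the free phenol it is 2,4-dimethoxyresorcinol. There C4a is the one open carbon ortho to a hydroxyl (C8a-OH) and para to the other (C7-OH), and C8a-OH is the one hydroxyl with an open ortho carbon.
2. Last disconnection: the 6',7'-catechol of unit B (primed atoms) travels as a methylenedioxy ring and is freed at the end.
3. Key disconnection: C4-C4a and O1-C2 of pyranone ring A. This leads back to 2,4-dimethoxybenzene-1,3-diol and the α-formyl ester of 6,7-methylenedioxycoumarin-3-acetate (formyl carbon = C4, α-carbon = C3, ester carbon = C2; C3-C3' already in place).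
4. Formyl ester: sesamol, ortho-formylation, Perkin annulation with succinic anhydride (closes pyranone ring B, leaves CH2CO2H on C3'), esterification, titanium-mediated formylation with ethyl formate. Diol: 2,6-dimethoxyphenol, MOM ether, ortho-lithiation/borylation/oxidation, deprotection.
5. Ring order: pyranone ring B (step 5), then pyranone ring A (step 8). Both benzo rings and the dioxole are bought.

Key step: step 8

Remark: 15 is drawn as its aldehyde tautomer but should exist largely as the hydroxymethylene enol; its labile α-carbon becomes sp2 C3, and the target has no stereocentre and no hindered axis (C4 and C4' carry hydrogen), so nothing stereochemical has to be set.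

## Route

Step 1
Reactants: 1 2,6-dimethoxyphenol
Product: 2 1,3-dimethoxy-2-(methoxymethoxy)benzene
Conditions: MOMCl, i-Pr2NEt, CH2Cl2, 0 °C to rt
Reagents that add atoms: chloromethyl methyl ether (MOMCl), COCCl
Why: Williamson-type O-alkylation of the phenol with an α-chloro ether, giving an acetal that withstands organolithium reagents and has no open ortho carbon of its own to steer metalation to.

Step 2
Reactants: 2 1,3-dimethoxy-2-(methoxymethoxy)benzene
Product: 5 2,4-dimethoxy-3-(methoxymethoxy)phenol, via aryllithium 3 (not isolated), via lithium aryltrimethoxyborate 4 (not isolated)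
Conditions: n-BuLi, TMEDA, THF, 0 °C; B(OMe)3, −78 °C to rt; AcOH, 30% aq. H2O2, 0 °C to rt
Reagents that add atoms: hydrogen peroxide, OO (the phenol oxygen of 5); n-butyllithium, [Li]CCCC (lithium of 3 and 4 only); trimethyl borate, COB(OC)OC (boron and methoxy groups of 4 only)
Why: Directed ortho-metalation followed by borylation-oxidation; in symmetric 2 the two carbons ortho to a methoxy group are equivalent, so one aryllithium should form, and the 1,2-aryl shift from boron to peroxide oxygen places the hydroxyl exactly there.

Step 3
Reactants: 5 2,4-dimethoxy-3-(methoxymethoxy)phenol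
Product: 6 2,4-dimethoxybenzene-1,3-diol
Conditions: HCl (ca. 1 M in MeOH), Ar, rt to 40 °C
Reagents that add atoms: none
Why: Acid-catalysed acetal exchange (MOM cleavage), in which the large excess of methanol should trap the oxocarbenium ion as dimethoxymethane before it can alkylate the electron-rich ring, while the aryl methyl ethers are untouched.

Step 4
Reactants: 7 sesamol (1,3-benzodioxol-5-ol)
Product: 8 6-hydroxy-1,3-benzodioxole-5-carbaldehyde
Conditions: MgCl2, Et3N, (CH2O)n, MeCN, reflux; aq. HCl
Reagents that add atoms: formaldehyde (as paraformaldehyde), C=O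
Why: Casnati-Skattebøl ortho-formylation, in which magnesium delivers formaldehyde to an ortho carbon and a second formaldehyde takes up hydride; of the two ortho carbons, the one not flanked by a dioxole oxygen should react.

Step 5
Reactants: 8 6-hydroxy-1,3-benzodioxole-5-carbaldehyde; 9 succinic anhydride
Product: 12 (6,7-methylenedioxy-2-oxo-2H-chromen-3-yl)acetic acid, via sodium phenoxide 10 (not isolated), via aryl hemisuccinate 11 (not isolated)
Conditions: NaOMe, MeOH, rt, evaporated to dryness; 9 (excess), melt, N2, 150-160 °C; aq. NaHCO3 extraction, then aq. HCl
Reagents that add atoms: sodium methoxide, C[O-].[Na+] (sodium of 10 and 11 only)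
Why: Perkin condensation in its succinic anhydride variant; phenoxide 10 opens the anhydride to 11, the α-methylene of the aryl ester adds intramolecularly to the aldehyde, dehydration closes pyranone ring B with CH2CO2H left on C3', and excess anhydride should hold back a second condensation of 12 with 8.

Step 6
Reactants: 12 (6,7-methylenedioxy-2-oxo-2H-chromen-3-yl)acetic acid
Product: 13 ethyl (6,7-methylenedioxy-2-oxo-2H-chromen-3-yl)acetate
Conditions: EtOH, cat. H2SO4, reflux
Reagents that add atoms: ethanol, CCO
Why: Fischer esterification, which the conjugated lactone and the dioxole tolerate because only catalytic acid in ethanol is present.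

Step 7
Reactants: 13 ethyl (6,7-methylenedioxy-2-oxo-2H-chromen-3-yl)acetate; 14 ethyl formate
Product: 15 ethyl 2-(6,7-methylenedioxy-2-oxo-2H-chromen-3-yl)-3-oxopropanoate
Conditions: 14 (excess), TiCl4 (3 equiv), Et3N (4 equiv), CH2Cl2, 0 °C to rt; H2O
Reagents that add atoms: none
Why: Titanium-mediated crossed Claisen condensation (α-formylation of an arylacetate-type ester), where soft enolisation by TiCl4/Et3N avoids any alkoxide or hydride base that could open the lactone or add to C4', and the non-enolisable formate in excess is the preferred acceptor.

Step 8
Reactants: 6 2,4-dimethoxybenzene-1,3-diol; 15 ethyl 2-(6,7-methylenedioxy-2-oxo-2H-chromen-3-yl)-3-oxopropanoate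
Product: 17 6',7'-O-methylene arteminorin C, via ring-open hydroxycinnamate 16 (not isolated)
Conditions: MeSO3H, Ar, 0 °C to rt (6 and 15 equimolar); poured onto ice-water
Reagents that add atoms: none
Why: In MeSO3H the formyl (hydroxymethylene) carbon of 15, the future C4, is protonated and attacked by C6 of diol 6, the future C4a, and loss of water gives hydroxycinnamate 16, whose E and Z forms should equilibrate in acid through the benzylic cation stabilised by the para C7 hydroxyl. The closest known reaction is the Pechmann condensation of resorcinols with ethyl α-formylarylacetates, which gives 3-arylcoumarins. Pyranone ring A closes by a 6-exo-trig acyl substitution in which the C8a hydroxyl of the Z isomer attacks ester carbon C2 and expels ethanol, an irreversible lactonisation that drains the equilibria before it. No stereocentre is formed, and the labile α-carbon of 15 ends as sp2 C3. The step needs site selectivity on the arene: C6 of 6 is ortho to one hydroxyl and para to the other, whereas C5 is served only by the two weaker methoxy donors (one twisted out of conjugation between two neighbours), an adduct there cannot lactonise and should revert, and the C7 hydroxyl has both ortho carbons blocked, so only one coumarin can result. It also needs chemoselectivity: the equimolar charge and fast loss of the acidic α-proton should hold back capture of the benzylic cation by a second arene, closure onto lactone carbon C2' would need a seven-membered ring, and the lactone and dioxole of unit B are inert to MeSO3H at room temperature.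

Step 9
Reactants: 17 6',7'-O-methylene arteminorin C
Product: 18 arteminorin C
Conditions: BCl3 (1 M in CH2Cl2, 6 equiv), CH2Cl2, −20 °C to rt, followed closely; THF-H2O quench
Reagents that add atoms: none
Why: Lewis-acid demethylenation, in which BCl3 opens the aryl acetal through an aryloxy-stabilised oxocarbenium ion, a path closed to methyl ethers (they need slower SN2 dealkylation); this is the known BCl3 preference for methylenedioxy over methoxy arenes, and the aqueous quench releases the bridge carbon as formaldehyde.

## Compound list

1 | 2,6-dimethoxyphenol | COc1cccc(OC)c1O | starting material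
2 | 1,3-dimethoxy-2-(methoxymethoxy)benzene | COCOc1c(OC)cccc1OC | intermediate
3 | [2,4-dimethoxy-3-(methoxymethoxy)phenyl]lithium | [Li]c1ccc(OC)c(OCOC)c1OC | intermediate (not isolated)
4 | lithium [2,4-dimethoxy-3-(methoxymethoxy)phenyl]trimethoxyborate | [Li+].CO[B-](OC)(OC)c1ccc(OC)c(OCOC)c1OC | intermediate (not isolated)
5 | 2,4-dimethoxy-3-(methoxymethoxy)phenol | COCOc1c(OC)ccc(O)c1OC | intermediate
6 | 2,4-dimethoxybenzene-1,3-diol | COc1ccc(O)c(OC)c1O | intermediate
7 | sesamol (1,3-benzodioxol-5-ol) | Oc1ccc2OCOc2c1 | starting material
8 | 6-hydroxy-1,3-benzodioxole-5-carbaldehyde | O=Cc1cc2OCOc2cc1O | intermediate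
9 | succinic anhydride | O=C1CCC(=O)O1 | starting material
10 | sodium 6-formyl-1,3-benzodioxol-5-olate | [Na+].[O-]c1cc2OCOc2cc1C=O | intermediate (not isolated)
11 | sodium 4-[(6-formyl-1,3-benzodioxol-5-yl)oxy]-4-oxobutanoate | [Na+].[O-]C(=O)CCC(=O)Oc1cc2OCOc2cc1C=O | intermediate (not isolated)
12 | (6,7-methylenedioxy-2-oxo-2H-chromen-3-yl)acetic acid | OC(=O)Cc1cc2cc3OCOc3cc2oc1=O | intermediate
13 | ethyl (6,7-methylenedioxy-2-oxo-2H-chromen-3-yl)acetate | CCOC(=O)Cc1cc2cc3OCOc3cc2oc1=O | intermediate
14 | ethyl formate | CCOC=O | starting material
15 | ethyl 2-(6,7-methylenedioxy-2-oxo-2H-chromen-3-yl)-3-oxopropanoate (racemic, enolisable; aldehyde tautomer drawn) | CCOC(=O)C(C=O)c1cc2cc3OCOc3cc2oc1=O | intermediate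
16 | ethyl (Z)-3-(2,4-dihydroxy-3,5-dimethoxyphenyl)-2-(6,7-methylenedioxy-2-oxo-2H-chromen-3-yl)prop-2-enoate | CCOC(=O)/C(c1cc2cc3OCOc3cc2oc1=O)=C\c1cc(OC)c(O)c(OC)c1O | intermediate (not isolated)
17 | 6',7'-O-methylene arteminorin C (7-hydroxy-6,8-dimethoxy-3-(6,7-methylenedioxy-2-oxo-2H-chromen-3-yl)-2H-chromen-2-one) | COc1cc2cc(-c3cc4cc5OCOc5cc4oc3=O)c(=O)oc2c(OC)c1O | intermediate
18 | arteminorin C | COc1cc2cc(-c3cc4cc(O)c(O)cc4oc3=O)c(=O)oc2c(OC)c1O | target

## Step count

Total step count: 9.
Longest linear sequence: 6 steps (steps 4 to 9, from sesamol 7). The diol branch (steps 1 to 3) joins at step 8.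

## Steps most likely to fail

**Step 8.** Four things may go wrong:
- acid-induced deformylation of 15;
- oxidative or oligomeric loss of the very electron-rich diol before the C-C bond forms;
- competing attack through the methoxy-activated C5;
- capture of the benzylic cation by a second arene.

The fallback builds ring A from the other side, through an aldol-type C3=C4 bond instead of the C4-C4a arylation. It sets out from 6 and 12. Magnesium-mediated ortho-formylation of 6 (MgCl2, Et3N, paraformaldehyde, MeCN, reflux) can only strike the one open ortho carbon and should give 2,4-dihydroxy-3,5-dimethoxybenzaldehyde F1. Perkin-Oglialoro condensation of F1 with acid 12 (Ac2O, Et3N, 110 °C) should give 7-O-acetyl-6',7'-O-methylene arteminorin C F2. Methanolysis of the aryl acetate (HCl, MeOH, 40 °C) comes back to the route at 17.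

**Step 9.** The dioxole sits on an electron-poor coumarin and may open slowly. Meanwhile boron bound to the C7 oxygen may chelate and dealkylate the neighbouring methoxy groups, above all the hindered one on C8, and the bicoumarin may dissolve poorly.

The fallback changes the order of events so that no methyl ether is present when the Lewis acid is used. It sets out from 15. BCl3 in CH2Cl2 (0 °C to rt, aqueous quench) should give ethyl 2-(6,7-dihydroxy-2-oxo-2H-chromen-3-yl)-3-oxopropanoate F3. Condensation of F3 with 6 in MeSO3H as in step 8 comes back to the route directly at 18. The esculetin ring is far less nucleophilic than 6, so the free catechol should stay a spectator.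

Oxidative demethylenation of 17 with Pb(OAc)4 is not an alternative. Tetravalent lead would attack the free 2,6-dimethoxyphenol unit of ring A (Wessely-type acetoxylation).

**Step 7.** TiCl4 may be tied up by the lactone carbonyl and the dioxole oxygens. Enolisation could then stay incomplete, or self-Claisen condensation of 13 could compete.

The fallback replaces the Claisen acylation by a neutral aminomethylenation. It sets out from 13. Heating with tert-butoxybis(dimethylamino)methane (Bredereck's reagent, toluene, 100 °C) should give ethyl (E)-3-(dimethylamino)-2-(6,7-methylenedioxy-2-oxo-2H-chromen-3-yl)prop-2-enoate F4. Hydrolysis of the enamine (2 M aq. HCl, THF, rt) comes back to the route at 15.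

## Further compounds

F1 | step 8 | 2,4-dihydroxy-3,5-dimethoxybenzaldehyde | COc1cc(C=O)c(O)c(OC)c1O
F2 | step 8 | 7-O-acetyl-6',7'-O-methylene arteminorin C | COc1cc2cc(-c3cc4cc5OCOc5cc4oc3=O)c(=O)oc2c(OC)c1OC(C)=O
F3 | step 9 | ethyl 2-(6,7-dihydroxy-2-oxo-2H-chromen-3-yl)-3-oxopropanoate (racemic, enolisable) | CCOC(=O)C(C=O)c1cc2cc(O)c(O)cc2oc1=O
F4 | step 7 | ethyl (E)-3-(dimethylamino)-2-(6,7-methylenedioxy-2-oxo-2H-chromen-3-yl)prop-2-enoate | CCOC(=O)/C(=C/N(C)C)c1cc2cc3OCOc3cc2oc1=O
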